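**Retrosynthetic overview**

1. The target is a 14-membered lactone, numbered O1, C2 (lactone carbonyl) round to C14 (carrying ethyl). The plan rests on its ring-cis trisubstituted C7=C8 alkene, whose methyl-bearing C7 is homoallylic to the tertiary C5 hydroxyl. The C7 methyl is removed and C7=C8 is taken back to a C7≡C8 cycloalkyne, to be refunctionalised by syn delivery of silicon from O5.
2. The cycloalkyne is opened at C7–C8 to a seco ester with two methyl-capped alkynes. Ring-closing alkyne metathesis forms the only ring, the 14-membered one.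
3. The seco ester comes from acid 29 (C2–C7) and alcohol 17 (C8–C14) by esterification at O1–C2. The C4 ketone is unveiled just before ring closure.
4. Alcohol 17 comes from a Stille union at C11–C12 of 2-bromoalkene 9 (C9 by auxiliary alkylation) with Z-stannane 16 (C14 by asymmetric transfer hydrogenation, C12=C13 by anti-carbomagnesiation).
5. Acid 29 comes from an auxiliary-controlled syn aldol (C3) on aldehyde 24. Its C5 centre comes from asymmetric epoxidation of mono-silylated 2-methylidenepropane-1,3-diol and propynyl opening.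

Key step: step 22

Assumption: the primary hydroxyl on the C5 hydroxymethyl group is carried as a tert-butyldiphenylsilyl ether, so that the triethylsilyl ethers on O4 and O5 can be removed beside it in step 20.
Assumption: once the C4 ketone is in place (step 21), C3 lies between two carbonyl groups and is treated as base-labile; steps 22–27 therefore use only neutral or weakly acidic conditions.

**Route**

Step 1
Reactants: 1 (4R)-4-benzyl-3-propanoyl-1,3-oxazolidin-2-one; 2 2,3-dibromoprop-1-ene
Product: 4 (4R)-4-benzyl-3-[(2S)-4-bromo-2-methylpent-4-enoyl]-1,3-oxazolidin-2-one, via sodium Z-enolate 3 (not isolated)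
Conditions: NaN(SiMe3)2, THF, −78 °C; then 2, −78 → −40 °C
Reagents that add atoms: none
Why: Evans asymmetric alkylation: the chelated sodium Z-enolate is shielded on one face by the benzyl group of the (R)-auxiliary, and the allylic bromide should enter from the open face, which sets C9 as (S).

Step 2
Reactants: 4 (4R)-4-benzyl-3-[(2S)-4-bromo-2-methylpent-4-enoyl]-1,3-oxazolidin-2-one
Product: 5 (2S)-4-bromo-2-methylpent-4-en-1-ol
Conditions: LiBH4, MeOH (1 equiv), Et2O, 0 °C
Reagents that add atoms: none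
Why: Reductive cleavage of the N-acyl oxazolidinone by LiBH4 (hydride attack at the exocyclic carbonyl) should give the primary alcohol without touching the alkenyl bromide or the new stereocentre, and it returns the auxiliary.

Step 3
Reactants: 5 (2S)-4-bromo-2-methylpent-4-en-1-ol
Product: 6 (2S)-4-bromo-2-methylpent-4-enal
Conditions: Dess–Martin periodinane, CH2Cl2, 0 °C → rt; used at once
Reagents that add atoms: none
Why: Dess–Martin oxidation of a primary alcohol under non-basic conditions should give the α-branched aldehyde without epimerisation.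

Step 4
Reactants: 6 (2S)-4-bromo-2-methylpent-4-enal
Product: 7 (3S)-5-bromo-3-methylhex-5-en-1-yne
Conditions: dimethyl (1-diazo-2-oxopropyl)phosphonate, K2CO3, MeOH, 0 °C → rt
Reagents that add atoms: dimethyl (1-diazo-2-oxopropyl)phosphonate, COP(=O)(OC)C(=[N+]=[N-])C(C)=O
Why: Ohira–Bestmann (Seyferth–Gilbert) homologation: the diazomethylphosphonate anion formed by methanolysis adds to the aldehyde and the resulting alkylidene carbene rearranges by 1,2-hydrogen shift to the terminal alkyne, under conditions mild enough for the α-alkyl stereocentre and the alkenyl bromide.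

Step 5
Reactants: 7 (3S)-5-bromo-3-methylhex-5-en-1-yne
Product: 9 (4S)-6-bromo-4-methylhept-6-en-2-yne, via lithium acetylide 8 (not isolated)
Conditions: LiN(SiMe3)2, THF, −78 °C; then MeI, −78 °C → rt
Reagents that add atoms: iodomethane, CI
Why: Deprotonation of the terminal alkyne by a lithium amide (which does not exchange the alkenyl bromide) and SN2 methylation of the acetylide installs the methyl cap that alkyne metathesis needs.

Step 6
Reactants: 10 bis(trimethylsilyl)acetylene; 11 propanoyl chloride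
Product: 12 1-(trimethylsilyl)pent-1-yn-3-one
Conditions: AlCl3, CH2Cl2, 0 °C
Reagents that add atoms: none
Why: Friedel–Crafts-type acylation of a silylalkyne (ipso attack of the acylium–AlCl3 complex with loss of one Me3Si group) is a standard entry to silyl ynones.

Step 7
Reactants: 12 1-(trimethylsilyl)pent-1-yn-3-one
Product: 13 (3S)-1-(trimethylsilyl)pent-1-yn-3-ol
Conditions: Ru(p-cymene)[(S,S)-TsNCHPhCHPhNH] (cat.), i-PrOH, rt
Reagents that add atoms: none
Why: Noyori asymmetric transfer hydrogenation of an alkynyl ketone: the (S,S)-diamine ruthenium hydride transfers hydride and proton through a six-membered transition state to the carbonyl face that gives the (S)-propargylic alcohol, which sets C14.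

Step 8
Reactants: 13 (3S)-1-(trimethylsilyl)pent-1-yn-3-ol
Product: 14 (3S)-pent-1-yn-3-ol
Conditions: K2CO3 (cat.), MeOH, rt
Reagents that add atoms: none
Why: Carbonate-catalysed methanolysis cleaves the C(sp)–Si bond and leaves the carbinol stereocentre untouched.

Step 9
Reactants: 14 (3S)-pent-1-yn-3-ol
Product: 16 (1Z,3S)-2-methyl-1-(tributylstannyl)pent-1-en-3-ol, via cyclic alkenylmagnesium alkoxide 15 (not isolated)
Conditions: MeMgBr (3 equiv), CuI (10 mol %), THF, −10 °C → rt; then Bu3SnCl, 0 °C → rt; aq. NH4Cl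
Reagents that add atoms: methylmagnesium bromide, C[Mg]Br; tributyltin chloride, CCCC[Sn](Cl)(CCCC)CCCC
Why: Copper-catalysed anti-carbomagnesiation of a propargylic alkoxide adds methyl to the internal and magnesium to the terminal alkyne carbon within a five-membered chelate, and stannylation of this alkenyl Grignard with retention should give the stannane with tin cis to the carbinol carbon, which fixes the later C12=C13 geometry as ring-cis (12Z).

Step 10
Reactants: 9 (4S)-6-bromo-4-methylhept-6-en-2-yne; 16 (1Z,3S)-2-methyl-1-(tributylstannyl)pent-1-en-3-ol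
Product: 17 (3S,4Z,8S)-4,8-dimethyl-6-methylideneundec-4-en-9-yn-3-ol
Conditions: Pd(PPh3)4 (5 mol %), CuI (10 mol %), CsF, DMF, 45 °C
Reagents that add atoms: none
Why: Stille cross-coupling (copper and fluoride assisted) of a 2-bromo-1-alkene with an alkenylstannane proceeds with retention at both sp2 carbons and tolerates the free hydroxyl, so the 2-substituted 12Z diene should form directly.

Step 11
Reactants: 18 2-methylidenepropane-1,3-diol
Product: 19 2-{[tert-butyl(diphenyl)silyl]oxymethyl}prop-2-en-1-ol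
Conditions: t-BuPh2SiCl (1 equiv), imidazole, THF, 0 °C; diol 18 in threefold excess
Reagents that add atoms: tert-butyl(chloro)diphenylsilane, CC(C)(C)[Si](Cl)(c1ccccc1)c1ccccc1
Why: Statistical silylation of a symmetrical diol used in excess should give mainly the mono-ether, and the bulky silyl group is chosen to outlast every later fluoride and acid step but the last.

Step 12
Reactants: 19 2-{[tert-butyl(diphenyl)silyl]oxymethyl}prop-2-en-1-ol
Product: 20 [(2S)-2-{[tert-butyl(diphenyl)silyl]oxymethyl}oxiran-2-yl]methanol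
Conditions: Ti(OiPr)4 (cat.), L-(+)-diisopropyl tartrate (cat.), t-BuOOH, 4 Å molecular sieves, CH2Cl2, −20 °C
Reagents that add atoms: tert-butyl hydroperoxide, CC(C)(C)OO
Why: Sharpless asymmetric epoxidation of a 2-substituted allylic alcohol: the titanium L-(+)-tartrate complex delivers oxygen to one enantiotopic alkene face and thereby tells the two oxygenated arms apart, which sets C5 (as (S) in 20).

Step 13
Reactants: 20 [(2S)-2-{[tert-butyl(diphenyl)silyl]oxymethyl}oxiran-2-yl]methanol
Product: 21 (2R)-2-{[tert-butyl(diphenyl)silyl]oxymethyl}hex-4-yne-1,2-diol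
Conditions: CH3C≡CLi, Et2AlCl, toluene, 0 °C; then 20, 0 °C → rt; aq. potassium sodium tartrate
Reagents that add atoms: prop-1-ynyllithium, [Li]C#CC
Why: Hydroxyl-directed opening of a 2,3-epoxy alcohol by an alkynylalane: the aluminium alkoxide activates the oxirane and the propynyl group should attack the unsubstituted CH2 carbon, so the C5 centre is not touched and the methyl-capped alkyne for C7 is in place.

Step 14
Reactants: 21 (2R)-2-{[tert-butyl(diphenyl)silyl]oxymethyl}hex-4-yne-1,2-diol
Product: 22 (2R)-2-{[tert-butyl(diphenyl)silyl]oxymethyl}-1,2-bis(triethylsilyloxy)hex-4-yne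
Conditions: Et3SiOSO2CF3 (2.4 equiv), 2,6-lutidine, CH2Cl2, −78 → 0 °C
Reagents that add atoms: triethylsilyl trifluoromethanesulfonate, CC[Si](CC)(CC)OS(=O)(=O)C(F)(F)F
Why: Silylation with a silyl triflate and a hindered pyridine base is strong enough for the tertiary hydroxyl and gives the bis-ether.

Step 15
Reactants: 22 (2R)-2-{[tert-butyl(diphenyl)silyl]oxymethyl}-1,2-bis(triethylsilyloxy)hex-4-yne
Product: 24 (2S)-2-{[tert-butyl(diphenyl)silyl]oxymethyl}-2-(triethylsilyloxy)hex-4-ynal, via alkoxysulfonium chloride 23 (not isolated)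
Conditions: (COCl)2, DMSO, CH2Cl2, −78 → −40 °C; then Et3N, → 0 °C
Reagents that add atoms: none
Why: Under Swern conditions a primary triethylsilyl ether is cleaved by the chlorosulfonium salt and oxidised in the same flask, while the tertiary triethylsilyl and the tert-butyldiphenylsilyl ethers should stay; the aldehyde has no α-hydrogen and cannot epimerise.

Step 16
Reactants: 24 (2S)-2-{[tert-butyl(diphenyl)silyl]oxymethyl}-2-(triethylsilyloxy)hex-4-ynal; 1 (4R)-4-benzyl-3-propanoyl-1,3-oxazolidin-2-one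
Product: 26 (4R)-4-benzyl-3-[(2R,3R,4S)-4-{[tert-butyl(diphenyl)silyl]oxymethyl}-3-hydroxy-2-methyl-4-(triethylsilyloxy)oct-6-ynoyl]-1,3-oxazolidin-2-one, via dibutylboron Z-enolate 25 (not isolated)
Conditions: 1, Bu2BOTf, i-Pr2NEt, CH2Cl2, −78 → 0 °C; then 24, −78 → 0 °C; then pH 7 buffer, MeOH, H2O2, 0 °C
Reagents that add atoms: none
Why: Evans syn aldol: the Z boron enolate reacts through a closed Zimmerman–Traxler transition state on the enolate face left open by the (R)-benzyl auxiliary, which sets C3 as (R) whichever face of the hindered aldehyde is attacked (C4, expected (R), is oxidised later).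

Step 17
Reactants: 26 aldol adduct (as named in step 16)
Product: 27 (4R)-4-benzyl-3-[(2R,3R,4S)-4-{[tert-butyl(diphenyl)silyl]oxymethyl}-2-methyl-3,4-bis(triethylsilyloxy)oct-6-ynoyl]-1,3-oxazolidin-2-one
Conditions: Et3SiOSO2CF3, 2,6-lutidine, CH2Cl2, −78 → 0 °C
Reagents that add atoms: triethylsilyl trifluoromethanesulfonate, CC[Si](CC)(CC)OS(=O)(=O)C(F)(F)F
Why: Silyl triflate protection of the hindered secondary hydroxyl prevents retro-aldol cleavage and self-acylation in the next two steps.

Step 18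
Reactants: 27 silylated imide (as named in step 17)
Product: 29 (2R,3R,4S)-4-{[tert-butyl(diphenyl)silyl]oxymethyl}-2-methyl-3,4-bis(triethylsilyloxy)oct-6-ynoic acid, via peroxy acid 28 (not isolated)
Conditions: LiOH, H2O2, THF–H2O, 0 °C; then aq. Na2SO3; dilute HCl to pH 4
Reagents that add atoms: hydrogen peroxide, OO
Why: Lithium hydroperoxide attacks the exocyclic imide carbonyl selectively, and sulfite reduction of the peroxy acid gives the carboxylic acid with the α-stereocentre intact.

Step 19
Reactants: 29 acid (as named in step 18); 17 (3S,4Z,8S)-4,8-dimethyl-6-methylideneundec-4-en-9-yn-3-ol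
Product: 31 (3S,4Z,8S)-4,8-dimethyl-6-methylideneundec-4-en-9-yn-3-yl (2R,3R,4S)-4-{[tert-butyl(diphenyl)silyl]oxymethyl}-2-methyl-3,4-bis(triethylsilyloxy)oct-6-ynoate, via mixed anhydride 30 (not isolated)
Conditions: 2,4,6-Cl3C6H2COCl, Et3N, THF, rt; then 17, DMAP, toluene, rt → 40 °C
Reagents that add atoms: none
Why: Yamaguchi esterification: DMAP attacks the mixed 2,4,6-trichlorobenzoic anhydride at the less hindered aliphatic carbonyl and the acylpyridinium acylates the secondary allylic alcohol, a method suited to hindered partners.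

Step 20
Reactants: 31 bis(triethylsilyl) seco diyne ester (as named in step 19)
Product: 32 (3S,4Z,8S)-4,8-dimethyl-6-methylideneundec-4-en-9-yn-3-yl (2R,3R,4S)-4-{[tert-butyl(diphenyl)silyl]oxymethyl}-3,4-dihydroxy-2-methyloct-6-ynoate
Conditions: HF·pyridine, pyridine, THF, 0 °C → rt
Reagents that add atoms: none
Why: Buffered HF·pyridine cleaves the secondary and tertiary triethylsilyl ethers far faster than the primary tert-butyldiphenylsilyl ether, and the acidic medium avoids lactonisation of the freed C5 hydroxyl onto the ester.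

Step 21
Reactants: 32 seco diyne diol (as named in step 20)
Product: 33 (3S,4Z,8S)-4,8-dimethyl-6-methylideneundec-4-en-9-yn-3-yl (2R,4S)-4-{[tert-butyl(diphenyl)silyl]oxymethyl}-4-hydroxy-2-methyl-3-oxooct-6-ynoate
Conditions: Dess–Martin periodinane, CH2Cl2, 0 °C → rt
Reagents that add atoms: none
Why: Dess–Martin oxidation converts the secondary C4 carbinol into the ketone while the tertiary C5 hydroxyl cannot be oxidised; the non-basic medium should preserve the now doubly activated C3 centre.

Step 22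
Reactants: 33 seco diyne keto ester with free C5 hydroxyl (as named in step 21)
Product: 34 (3R,5S,9S,12Z,14S)-5-{[tert-butyl(diphenyl)silyl]oxymethyl}-14-ethyl-5-hydroxy-3,9,13-trimethyl-11-methylidene-1-oxacyclotetradec-12-en-7-yne-2,4-dione
Conditions: Mo(≡CC6H4-4-OMe)(OSiPh3)3 (10 mol %), 5 Å molecular sieves, toluene (2 mM), rt → 60 °C
Reagents that add atoms: none
Why: Ring-closing alkyne metathesis: the molybdenum alkylidyne adds to one methyl-capped alkyne to give a metallacyclobutadiene, cycloreverts to a substrate-bound alkylidyne with loss of but-2-yne, and repeats the sequence on the second alkyne within the same molecule to form the C7≡C8 bond. The closest known reaction type is the macrocyclising metathesis of diynes with triarylsilanolate molybdenum alkylidynes. The 14-membered ring (O1, C2 to C14) is closed end-to-end across C7–C8 and is large enough to hold the linear C6–C7≡C8–C9 unit. No stereocentre is formed, and C3, C5, C9 and C14 are carried through unchanged under neutral conditions. The step needs chemoselectivity for the two alkynes over the three C=C bonds and the carbonyl groups, which alkylidynes provide, and ring closure over oligomerisation, which high dilution and trapping of but-2-yne by the sieves should secure. Alkene geometry is not at stake here, because the ring-cis C7=C8 bond follows later from syn addition to the cycloalkyne.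

Step 23
Reactants: 34 cycloalkyne lactone (as named in step 22)
Product: 35 (3R,5S,9S,12Z,14S)-5-{[tert-butyl(diphenyl)silyl]oxymethyl}-5-(dimethylsilyloxy)-14-ethyl-3,9,13-trimethyl-11-methylidene-1-oxacyclotetradec-12-en-7-yne-2,4-dione
Conditions: ClSiMe2H, imidazole, CH2Cl2, 0 °C → rt; filtered, concentrated and used crude
Reagents that add atoms: chlorodimethylsilane, C[SiH](C)Cl
Why: Silylation of the tertiary hydroxyl by the small, reactive chlorosilane with a weak amine base gives the Si–H tether without exposing the β-keto lactone to strong base.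

Step 24
Reactants: 35 C5 dimethylsilyl ether (as named in step 23)
Product: 36 spiro oxasilolane in which O5–SiMe2 bridges to C7 and the C7=C8 alkene is ring-cis (C6 cis to C9)
Conditions: Pt2[(CH2=CHSiMe2)2O]3 (2 mol %), THF, rt
Reagents that add atoms: none
Why: Platinum-catalysed intramolecular hydrosilylation of a homopropargylic silyl ether: syn insertion of the alkyne in the 5-exo-dig mode places silicon on C7 and hydrogen on C8 on the same side, so the alkene must be ring-cis and the regiochemistry is fixed by the five-membered oxasilolane; under platinum catalysis alkynes react much faster than ketones or alkenes.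

Step 25
Reactants: 36 spiro oxasilolane (as described in step 24)
Product: 38 (3R,5S,7E,9S,12Z,14S)-5-{[tert-butyl(diphenyl)silyl]oxymethyl}-14-ethyl-5-hydroxy-7-iodo-3,9,13-trimethyl-11-methylidene-1-oxacyclotetradeca-7,12-diene-2,4-dione, via fluoroalkoxysilyl ether 37 (not isolated)
Conditions: N-iodosuccinimide, 2,6-lutidine, (CF3)2CHOH, 0 °C; then AcOH–THF–H2O, rt
Reagents that add atoms: N-iodosuccinimide, O=C1CCC(=O)N1I
Why: Iododesilylation (electrophilic ipso substitution): iodonium attack at the silicon-bearing C7 gives a β-silyl cation that loses silicon with retention of alkene geometry, so iodine takes the place of silicon (ring-cis alkene kept); in the weakly nucleophilic fluoroalcohol any iodonium formation on the diene should be reversible while desilylation is not, the buffered non-basic medium spares the β-keto lactone, and the silyl residue left on O5 is hydrolysed in the acidic aqueous work-up.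

Step 26
Reactants: 38 C7 iodide (as named in step 25)
Product: 39 (3R,5S,7Z,9S,12Z,14S)-5-{[tert-butyl(diphenyl)silyl]oxymethyl}-14-ethyl-5-hydroxy-3,7,9,13-tetramethyl-11-methylidene-1-oxacyclotetradeca-7,12-diene-2,4-dione
Conditions: Me4Sn, Pd(PPh3)4 (10 mol %), CuI (20 mol %), DMF, 50 °C
Reagents that add atoms: tetramethylstannane, C[Sn](C)(C)C
Why: Stille cross-coupling of an alkenyl iodide with tetramethyltin under neutral conditions transfers methyl to C7 with retention of configuration, completing the ring-cis trisubstituted alkene without exposing the β-keto lactone to base.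

Step 27
Reactants: 39 silyl-protected macrolide (as named in step 26)
Product: 40 (3R,5S,7Z,9S,12Z,14S)-14-ethyl-5-hydroxy-5-(hydroxymethyl)-3,7,9,13-tetramethyl-11-methylidene-1-oxacyclotetradeca-7,12-diene-2,4-dione
Conditions: HF·pyridine, THF, 0 °C → rt
Reagents that add atoms: none
Why: Fluoride cleavage of the primary silyl ether under mildly acidic conditions frees the hydroxymethyl group while avoiding base-induced epimerisation at C3 and acyl transfer to the C5 hydroxyl.

**Compound list**

1 | (4R)-4-benzyl-3-propanoyl-1,3-oxazolidin-2-one | CCC(=O)N1[C@H](Cc2ccccc2)COC1=O | starting material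
2 | 2,3-dibromoprop-1-ene | C=C(Br)CBr | starting material
3 | sodium Z-enolate of 1 | C/C=C(\[O-])N1[C@H](Cc2ccccc2)COC1=O.[Na+] | intermediate (not isolated)
4 | (4R)-4-benzyl-3-[(2S)-4-bromo-2-methylpent-4-enoyl]-1,3-oxazolidin-2-one | C=C(Br)C[C@H](C)C(=O)N1[C@H](Cc2ccccc2)COC1=O | intermediate
5 | (2S)-4-bromo-2-methylpent-4-en-1-ol | OC[C@@H](C)CC(Br)=C | intermediate
6 | (2S)-4-bromo-2-methylpent-4-enal | O=C[C@@H](C)CC(Br)=C | intermediate
7 | (3S)-5-bromo-3-methylhex-5-en-1-yne | C#C[C@@H](C)CC(Br)=C | intermediate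
8 | lithium acetylide of 7 | [Li]C#C[C@@H](C)CC(Br)=C | intermediate (not isolated)
9 | (4S)-6-bromo-4-methylhept-6-en-2-yne | CC#C[C@@H](C)CC(Br)=C | intermediate
10 | bis(trimethylsilyl)acetylene | C[Si](C)(C)C#C[Si](C)(C)C | starting material
11 | propanoyl chloride | CCC(Cl)=O | starting material
12 | 1-(trimethylsilyl)pent-1-yn-3-one | CCC(=O)C#C[Si](C)(C)C | intermediate
13 | (3S)-1-(trimethylsilyl)pent-1-yn-3-ol | CC[C@H](O)C#C[Si](C)(C)C | intermediate
14 | (3S)-pent-1-yn-3-ol | CC[C@H](O)C#C | intermediate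
15 | (5S)-5-ethyl-4-methyl-2,5-dihydro-1,2-oxamagnesole (cyclic alkenylmagnesium alkoxide) | CC[C@@H]1O[Mg]C=C1C | intermediate (not isolated)
16 | (1Z,3S)-2-methyl-1-(tributylstannyl)pent-1-en-3-ol | CC[C@H](O)/C(C)=C\[Sn](CCCC)(CCCC)CCCC | intermediate
17 | (3S,4Z,8S)-4,8-dimethyl-6-methylideneundec-4-en-9-yn-3-ol | CC#C[C@@H](C)CC(=C)/C=C(/C)[C@H](CC)O | intermediate
18 | 2-methylidenepropane-1,3-diol | C=C(CO)CO | starting material
19 | 2-{[tert-butyl(diphenyl)silyl]oxymethyl}prop-2-en-1-ol | C=C(CO)CO[Si](c1ccccc1)(c1ccccc1)C(C)(C)C | intermediate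
20 | [(2S)-2-{[tert-butyl(diphenyl)silyl]oxymethyl}oxiran-2-yl]methanol | OC[C@@]1(CO[Si](c2ccccc2)(c2ccccc2)C(C)(C)C)CO1 | intermediate
21 | (2R)-2-{[tert-butyl(diphenyl)silyl]oxymethyl}hex-4-yne-1,2-diol | OC[C@@](O)(CO[Si](c1ccccc1)(c1ccccc1)C(C)(C)C)CC#CC | intermediate
22 | (2R)-2-{[tert-butyl(diphenyl)silyl]oxymethyl}-1,2-bis(triethylsilyloxy)hex-4-yne | CC[Si](CC)(CC)OC[C@@](O[Si](CC)(CC)CC)(CO[Si](c1ccccc1)(c1ccccc1)C(C)(C)C)CC#CC | intermediate
23 | alkoxydimethylsulfonium chloride formed from 22 at the primary oxygen | C[S+](C)OC[C@@](O[Si](CC)(CC)CC)(CO[Si](c1ccccc1)(c1ccccc1)C(C)(C)C)CC#CC.[Cl-] | intermediate (not isolated)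
24 | (2S)-2-{[tert-butyl(diphenyl)silyl]oxymethyl}-2-(triethylsilyloxy)hex-4-ynal | O=C[C@@](O[Si](CC)(CC)CC)(CO[Si](c1ccccc1)(c1ccccc1)C(C)(C)C)CC#CC | intermediate
25 | dibutylboron Z-enolate of 1 | C/C=C(\OB(CCCC)CCCC)N1[C@H](Cc2ccccc2)COC1=O | intermediate (not isolated)
26 | (4R)-4-benzyl-3-[(2R,3R,4S)-4-{[tert-butyl(diphenyl)silyl]oxymethyl}-3-hydroxy-2-methyl-4-(triethylsilyloxy)oct-6-ynoyl]-1,3-oxazolidin-2-one | O=C(N1[C@H](Cc2ccccc2)COC1=O)[C@H](C)[C@@H](O)[C@@](O[Si](CC)(CC)CC)(CO[Si](c1ccccc1)(c1ccccc1)C(C)(C)C)CC#CC | intermediate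
27 | (4R)-4-benzyl-3-[(2R,3R,4S)-4-{[tert-butyl(diphenyl)silyl]oxymethyl}-2-methyl-3,4-bis(triethylsilyloxy)oct-6-ynoyl]-1,3-oxazolidin-2-one | O=C(N1[C@H](Cc2ccccc2)COC1=O)[C@H](C)[C@@H](O[Si](CC)(CC)CC)[C@@](O[Si](CC)(CC)CC)(CO[Si](c1ccccc1)(c1ccccc1)C(C)(C)C)CC#CC | intermediate
28 | peroxy acid corresponding to 29 | OOC(=O)[C@H](C)[C@@H](O[Si](CC)(CC)CC)[C@@](O[Si](CC)(CC)CC)(CO[Si](c1ccccc1)(c1ccccc1)C(C)(C)C)CC#CC | intermediate (not isolated)
29 | (2R,3R,4S)-4-{[tert-butyl(diphenyl)silyl]oxymethyl}-2-methyl-3,4-bis(triethylsilyloxy)oct-6-ynoic acid | OC(=O)[C@H](C)[C@@H](O[Si](CC)(CC)CC)[C@@](O[Si](CC)(CC)CC)(CO[Si](c1ccccc1)(c1ccccc1)C(C)(C)C)CC#CC | intermediate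
30 | mixed anhydride of 29 with 2,4,6-trichlorobenzoic acid | O=C(OC(=O)c1c(Cl)cc(Cl)cc1Cl)[C@H](C)[C@@H](O[Si](CC)(CC)CC)[C@@](O[Si](CC)(CC)CC)(CO[Si](c1ccccc1)(c1ccccc1)C(C)(C)C)CC#CC | intermediate (not isolated)
31 | (3S,4Z,8S)-4,8-dimethyl-6-methylideneundec-4-en-9-yn-3-yl (2R,3R,4S)-4-{[tert-butyl(diphenyl)silyl]oxymethyl}-2-methyl-3,4-bis(triethylsilyloxy)oct-6-ynoate | CC#C[C@@H](C)CC(=C)/C=C(/C)[C@H](CC)OC(=O)[C@H](C)[C@@H](O[Si](CC)(CC)CC)[C@@](O[Si](CC)(CC)CC)(CO[Si](c1ccccc1)(c1ccccc1)C(C)(C)C)CC#CC | intermediate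
32 | (3S,4Z,8S)-4,8-dimethyl-6-methylideneundec-4-en-9-yn-3-yl (2R,3R,4S)-4-{[tert-butyl(diphenyl)silyl]oxymethyl}-3,4-dihydroxy-2-methyloct-6-ynoate | CC#C[C@@H](C)CC(=C)/C=C(/C)[C@H](CC)OC(=O)[C@H](C)[C@@H](O)[C@@](O)(CO[Si](c1ccccc1)(c1ccccc1)C(C)(C)C)CC#CC | intermediate
33 | (3S,4Z,8S)-4,8-dimethyl-6-methylideneundec-4-en-9-yn-3-yl (2R,4S)-4-{[tert-butyl(diphenyl)silyl]oxymethyl}-4-hydroxy-2-methyl-3-oxooct-6-ynoate (metathesis precursor) | CC#C[C@@H](C)CC(=C)/C=C(/C)[C@H](CC)OC(=O)[C@H](C)C(=O)[C@@](O)(CO[Si](c1ccccc1)(c1ccccc1)C(C)(C)C)CC#CC | intermediate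
34 | (3R,5S,9S,12Z,14S)-5-{[tert-butyl(diphenyl)silyl]oxymethyl}-14-ethyl-5-hydroxy-3,9,13-trimethyl-11-methylidene-1-oxacyclotetradec-12-en-7-yne-2,4-dione | C=C1/C=C(/C)[C@H](CC)OC(=O)[C@H](C)C(=O)[C@@](O)(CO[Si](c2ccccc2)(c2ccccc2)C(C)(C)C)CC#C[C@@H](C)C1 | intermediate
35 | C5 dimethylsilyl ether of 34 | C=C1/C=C(/C)[C@H](CC)OC(=O)[C@H](C)C(=O)[C@@](O[SiH](C)C)(CO[Si](c2ccccc2)(c2ccccc2)C(C)(C)C)CC#C[C@@H](C)C1 | intermediate
36 | spiro oxasilolane (O5–SiMe2–C7 bridge, ring-cis C7=C8) | C=C1/C=C(/C)[C@H](CC)OC(=O)[C@H](C)C(=O)[C@]2(CO[Si](c3ccccc3)(c3ccccc3)C(C)(C)C)O[Si](C)(C)/C(C2)=C/[C@@H](C)C1 | intermediate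
37 | C7 iodide carrying a (hexafluoropropan-2-yloxy)dimethylsilyl group on O5 | C=C1/C=C(/C)[C@H](CC)OC(=O)[C@H](C)C(=O)[C@@](O[Si](C)(C)OC(C(F)(F)F)C(F)(F)F)(CO[Si](c2ccccc2)(c2ccccc2)C(C)(C)C)C/C(I)=C\[C@@H](C)C1 | intermediate (not isolated)
38 | (3R,5S,7E,9S,12Z,14S)-5-{[tert-butyl(diphenyl)silyl]oxymethyl}-14-ethyl-5-hydroxy-7-iodo-3,9,13-trimethyl-11-methylidene-1-oxacyclotetradeca-7,12-diene-2,4-dione | C=C1/C=C(/C)[C@H](CC)OC(=O)[C@H](C)C(=O)[C@@](O)(CO[Si](c2ccccc2)(c2ccccc2)C(C)(C)C)C/C(I)=C\[C@@H](C)C1 | intermediate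
39 | (3R,5S,7Z,9S,12Z,14S)-5-{[tert-butyl(diphenyl)silyl]oxymethyl}-14-ethyl-5-hydroxy-3,7,9,13-tetramethyl-11-methylidene-1-oxacyclotetradeca-7,12-diene-2,4-dione | C=C1/C=C(/C)[C@H](CC)OC(=O)[C@H](C)C(=O)[C@@](O)(CO[Si](c2ccccc2)(c2ccccc2)C(C)(C)C)C/C(C)=C\[C@@H](C)C1 | intermediate
40 | (3R,5S,7Z,9S,12Z,14S)-14-ethyl-5-hydroxy-5-(hydroxymethyl)-3,7,9,13-tetramethyl-11-methylidene-1-oxacyclotetradeca-7,12-diene-2,4-dione | C=C1/C=C(/C)[C@H](CC)OC(=O)[C@H](C)C(=O)[C@@](O)(CO)C/C(C)=C\[C@@H](C)C1 | target

**Step count and risks**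

Total step count: 27. Longest linear sequence: 17 steps (steps 11–27, from diol 18).

Steps most likely to fail:

1. Step 22 (ring-closing alkyne metathesis). The alkylidyne may be deactivated through ligand exchange or chelation by the free tertiary hydroxyl next to the C4 ketone, or through protonolysis by the acidic β-keto ester, so that conversion stalls or oligomers form. The fallback sets out from 31 and comes back at 34. The metathesis is run one stage earlier on the fully silylated seco ester 31, which has neither a free hydroxyl nor the ketone, to give the 14-membered cycloalkyne bis(triethylsilyl) ether F1. HF·pyridine then frees both hydroxyls to give the cycloalkyne C4,C5-diol F2, and Dess–Martin oxidation of its secondary C4 carbinol gives 34.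

2. Step 21 (oxidation to the β-keto ester). Once the ketone is in place, C3 may lose its configuration by enolisation, in this step and in steps 23–27. The γ-hydroxy β-keto ester may also undergo acyl transfer from O1 to the C5 oxygen, and the periodinane may cleave the C4–C5 glycol. The fallback sets out from 32 and comes back at 39; it keeps C4 as a protected carbinol until the C7 methyl is in place. The secondary C4 hydroxyl of 32 is silylated selectively (Et3SiCl, imidazole) to give the C4 triethylsilyl ether with free C5 hydroxyl F3. Ring-closing alkyne metathesis as in step 22 gives the cycloalkyne F4. ClSiMe2H and imidazole give the C5 dimethylsilyl ether F5, and platinum-catalysed syn hydrosilylation gives the oxasilolane F6. Iododesilylation with N-iodosuccinimide in hexafluoropropan-2-ol passes through the fluoroalkoxysilyl ether F7 and gives, after hydrolysis, the C7 iodide F8. Stille methylation with Me4Sn gives the C7-methyl macrocycle F9, and buffered HF·pyridine removes the C4 triethylsilyl group to give the C4,C5-diol F10. Only then does Dess–Martin oxidation form the ketone, giving 39, so that C3 faces a single further step.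

3. Step 13 (alane opening of the epoxy alcohol). The Lewis-acidic aluminium may open the oxirane at its fully substituted carbon or trigger rearrangement to an aldehyde, in competition with attack at CH2. The fallback sets out from 20 and comes back at 22. The hydroxyl of 20 is silylated (Et3SiCl, imidazole) to give the epoxy triethylsilyl ether F11. CH3C≡CLi with BF3·OEt2 in THF at −78 °C then opens the oxirane at its CH2 carbon by a low-temperature SN2 path to give the tertiary alcohol F12, and Et3SiOSO2CF3 with 2,6-lutidine silylates the tertiary hydroxyl to give 22.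

Further compounds
F1 | step 22 | 14-membered cycloalkyne lactone with O4 and O5 as triethylsilyl ethers | C=C1/C=C(/C)[C@H](CC)OC(=O)[C@H](C)[C@@H](O[Si](CC)(CC)CC)[C@@](O[Si](CC)(CC)CC)(CO[Si](c2ccccc2)(c2ccccc2)C(C)(C)C)CC#C[C@@H](C)C1
F2 | step 22 | 14-membered cycloalkyne lactone C4,C5-diol | C=C1/C=C(/C)[C@H](CC)OC(=O)[C@H](C)[C@@H](O)[C@@](O)(CO[Si](c2ccccc2)(c2ccccc2)C(C)(C)C)CC#C[C@@H](C)C1
F3 | step 21 | seco diyne ester with C4 triethylsilyl ether and free C5 hydroxyl | CC#C[C@@H](C)CC(=C)/C=C(/C)[C@H](CC)OC(=O)[C@H](C)[C@@H](O[Si](CC)(CC)CC)[C@@](O)(CO[Si](c1ccccc1)(c1ccccc1)C(C)(C)C)CC#CC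
F4 | step 21 | cycloalkyne lactone with C4 triethylsilyl ether and free C5 hydroxyl | C=C1/C=C(/C)[C@H](CC)OC(=O)[C@H](C)[C@@H](O[Si](CC)(CC)CC)[C@@](O)(CO[Si](c2ccccc2)(c2ccccc2)C(C)(C)C)CC#C[C@@H](C)C1
F5 | step 21 | C5 dimethylsilyl ether of F4 | C=C1/C=C(/C)[C@H](CC)OC(=O)[C@H](C)[C@@H](O[Si](CC)(CC)CC)[C@@](O[SiH](C)C)(CO[Si](c2ccccc2)(c2ccccc2)C(C)(C)C)CC#C[C@@H](C)C1
F6 | step 21 | spiro oxasilolane with C4 triethylsilyl ether | C=C1/C=C(/C)[C@H](CC)OC(=O)[C@H](C)[C@@H](O[Si](CC)(CC)CC)[C@]2(CO[Si](c3ccccc3)(c3ccccc3)C(C)(C)C)O[Si](C)(C)/C(C2)=C/[C@@H](C)C1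
F7 | step 21 | C7 iodide with (hexafluoropropan-2-yloxy)dimethylsilyl group on O5 and C4 triethylsilyl ether | C=C1/C=C(/C)[C@H](CC)OC(=O)[C@H](C)[C@@H](O[Si](CC)(CC)CC)[C@@](O[Si](C)(C)OC(C(F)(F)F)C(F)(F)F)(CO[Si](c2ccccc2)(c2ccccc2)C(C)(C)C)C/C(I)=C\[C@@H](C)C1
F8 | step 21 | C7 iodide with C4 triethylsilyl ether and free C5 hydroxyl | C=C1/C=C(/C)[C@H](CC)OC(=O)[C@H](C)[C@@H](O[Si](CC)(CC)CC)[C@@](O)(CO[Si](c2ccccc2)(c2ccccc2)C(C)(C)C)C/C(I)=C\[C@@H](C)C1
F9 | step 21 | C7-methyl macrocycle with C4 triethylsilyl ether | C=C1/C=C(/C)[C@H](CC)OC(=O)[C@H](C)[C@@H](O[Si](CC)(CC)CC)[C@@](O)(CO[Si](c2ccccc2)(c2ccccc2)C(C)(C)C)C/C(C)=C\[C@@H](C)C1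
F10 | step 21 | C7-methyl macrocycle C4,C5-diol | C=C1/C=C(/C)[C@H](CC)OC(=O)[C@H](C)[C@@H](O)[C@@](O)(CO[Si](c2ccccc2)(c2ccccc2)C(C)(C)C)C/C(C)=C\[C@@H](C)C1
F11 | step 13 | triethylsilyl ether of epoxy alcohol 20 | CC[Si](CC)(CC)OC[C@@]1(CO[Si](c2ccccc2)(c2ccccc2)C(C)(C)C)CO1
F12 | step 13 | tertiary alcohol with primary triethylsilyl ether (2-{[tert-butyl(diphenyl)silyl]oxymethyl}-1-(triethylsilyloxy)hex-4-yn-2-ol) | CC[Si](CC)(CC)OC[C@@](O)(CO[Si](c1ccccc1)(c1ccccc1)C(C)(C)C)CC#CC
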